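The numbers in the tables stem from a simulated flask for an exercise; the scatter is artificial.

I decide to vary the loading of Q at fixed E and to judge each flask by the Z it holds at the end.

| flask | E | Q | remark | time |
|---|---|---|---|---|
| Saturday's | 1 M (fed, over 2.0 min) | 1 mol% | run made earlier |  |
| Monday's | 3 M (fed, over 2.0 min) | 1 mol% | run made earlier |  |
| winter | 1.5 M (fed, over 2.0 min) | 1 mol% |  | 6.0 min |
| noon | 1.5 M (fed, over 2.0 min) | 1.5 mol% |  | 6.0 min |
| spring | 1.5 M (fed, over 2.0 min) | 2.5 mol% |  | 6.0 min |

| run | time / min | Z / % | E / % |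
|---|---|---|---|
| Saturday's | 0.500 | 0.1 | 24.8 |
| Saturday's | 1.00 | 0.1 | 49.2 |
| Saturday's | 1.50 | 1.3 | 73.2 |
| Saturday's | 2.00 | 3.6 | 97.6 |
| Saturday's | 2.50 | 4.0 | 95.2 |
| Saturday's | 3.00 | 6.0 | 94.7 |
| Saturday's | 4.00 | 9.0 | 90.8 |
| Monday's | 0.500 | 0.3 | 24.4 |
| Monday's | 1.00 | 0.7 | 48.6 |
| Monday's | 1.50 | 2.9 | 72.4 |
| Monday's | 2.00 | 5.0 | 94.8 |
| Monday's | 2.50 | 7.5 | 92.5 |
| Monday's | 3.00 | 10.0 | 89.4 |
| Monday's | 4.00 | 14.6 | 84.6 |

(standard deviation of a reading: 0.5 percentage points)

- "hardly changes" means that all values lie within two and a half points (for a concentration: within two and a half percent of the largest)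
- percentages count the whole charge, also what has not yet gone in

- amount of Z at the end, in percent of the E charged for winter, noon, spring, in this order
- how that number moves from the first to the last of them (rises, then falls / rises all the way / falls all the way / falls, then rises / hardly changes)

After the feed, the Z readings give each run a pseudo-first-order constant k′, the fraction of the unreacted charge that turns to Z per minute. Saturday's flask reads 0.0288 min⁻¹ and Monday's 0.0533 min⁻¹, each with a scatter near 0.00354 min⁻¹.

These two numbers look odd together. Monday's flask holds 3.00 times Saturday's Q, yet its k′ reads 1.85 times as large. A step first order in E and blind to Q gives a factor of 1, and a step proportional to Q gives 3.00.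

The square root of the Q ratio, 1.73, lies within the scatter, as radical chains lead me to expect. So I carry the chain constant κ = 0.0298 min⁻¹, the k′ of a run divided by the square root of the ratio of its molar Q charge to Saturday's, averaged over both runs. But the loading was the same in both runs, so, as I wrote, “The Q order is therefore an assumption”.

Multiplying κ by the square root of each flask's Q ratio to Saturday's gives k′ of 0.0365 min⁻¹ for winter, 0.0447 min⁻¹ for noon and 0.0577 min⁻¹ for spring. The feed is steady, so the charge has stood 5.00 min on average. My forecast is therefore 17 %, 20 % and 25 %: the end value rises all the way.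

The flasks give 16.9 %, 20.4 % and 25.6 %: the end value rises all the way.

    Q → 2 D (k = 3.70 × 10⁻⁴ s⁻¹)
    E + D → J + Z (k = 69000 M⁻¹ s⁻¹)
    E + J → Z + J, rate k3*[J]*[E] (k = 380 M⁻¹ s⁻¹)
    2 J → L (k = 2.00 × 10⁶ M⁻¹ s⁻¹)

In winter, Q stood at 93.6 % of its charge at 3.00 min and J at 1.61 × 10⁻⁶ M, while E + J → Z + J ran with a first-order constant of 0.0367 min⁻¹ beside the 0.0365 min⁻¹ from κ, with a half-life of E by this step of 19 min at 3.35 min, shorter than the 26 h by E + D → J + Z. In spring, J stood at 2.55 × 10⁻⁶ M at 3.00 min, while the same step ran with a constant of 0.0581 min⁻¹ beside the 0.0577 min⁻¹ from κ, and the flask ended with 88 % of its Q left and 25.6 % Z.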